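The butyrolactone (O1, C2, C3, C4, C5) is opened at C3–C4 after adding one bond that the target lacks, from C3 to the benzylic CH2 carried by C4. C3, C4 and that carbon then make a cyclopropane fused to the lactone, and the extra bond, benzylic and alpha to the C2 carbonyl, is the one hydrogenolysis removes afterwards. A chiral dirhodium carboxamidate turns a (Z)-3-arylallyl diazoacetate, whose aryl group is the silylated 3-hydroxy-4-methoxyphenyl ring, into this bicycle in one operation, closing both rings and fixing C4. The vanillyl group then enters at C3 by trans-selective enolate alkylation.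

Key step: step 6

Remark on spectator groups: both phenols are carried as triisopropylsilyl (TIPS) ethers, which resist DBU, amide base and handling of the benzylic bromide better than smaller silyl ethers and fall together to fluoride in the last step.

Assumption on the catalyst: Rh2(5R-MEPY)4 is dirhodium tetrakis[methyl (5R)-2-oxopyrrolidine-5-carboxylate] (divalent rhodium). The sense of induction known for Z-substituted allylic diazoacetates with this catalyst family is taken to hold for this aryl group, so the 5R series should give the (1S,5R) ring fusion. The configuration is to be confirmed at lactone 12, and the antipodal catalyst used if it proves opposite.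

Step 1
Reactants: 1 5-bromo-2-methoxyphenol
Product: 2 (5-bromo-2-methoxyphenoxy)triisopropylsilane
Conditions: TIPSCl, imidazole, DMF, rt
Reagents that add atoms: chlorotriisopropylsilane (TIPSCl), CC(C)[Si](Cl)(C(C)C)C(C)C
Why: Imidazole-promoted O-silylation of a phenol (nucleophilic substitution at silicon) is general, and the bulky aryl silyl ether should tolerate every later coupling, base and hydrogenation step.

Step 2
Reactants: 2 (5-bromo-2-methoxyphenoxy)triisopropylsilane; 3 propargyl alcohol
Product: 4 3-[4-methoxy-3-(triisopropylsilyloxy)phenyl]prop-2-yn-1-ol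
Conditions: Pd(PhCN)2Cl2 (3 mol%), t-Bu3P·HBF4 (6 mol%), CuI (2 mol%), iPr2NH, dioxane, rt to 40 °C
Reagents that add atoms: none
Why: Sonogashira coupling, in which the bulky electron-rich phosphine lets zerovalent palladium insert into the deactivated aryl bromide near room temperature and the copper acetylide of the unprotected propargylic alcohol transmetallates cleanly.

Step 3
Reactants: 4 3-[4-methoxy-3-(triisopropylsilyloxy)phenyl]prop-2-yn-1-ol
Product: 5 (Z)-3-[4-methoxy-3-(triisopropylsilyloxy)phenyl]prop-2-en-1-ol
Conditions: H2 (1 atm), Pd/CaCO3 poisoned with Pb(OAc)2, quinoline, EtOAc, rt, stopped after one equivalent of H2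
Reagents that add atoms: none
Why: Poisoned-palladium semihydrogenation delivers both hydrogens to one face of the alkyne (syn addition), which fixes the Z geometry, and quinoline with control of hydrogen uptake should hold the reaction at the alkene.

Step 4
Reactants: 5 (Z)-3-[4-methoxy-3-(triisopropylsilyloxy)phenyl]prop-2-en-1-ol
Product: 6 (Z)-3-[4-methoxy-3-(triisopropylsilyloxy)phenyl]prop-2-en-1-yl bromoacetate
Conditions: BrCH2COBr, NaHCO3, MeCN, 0 °C
Reagents that add atoms: bromoacetyl bromide, BrCC(Br)=O
Why: Acylation of a primary allylic alcohol by an acid bromide (nucleophilic acyl substitution) is fast at 0 °C, and solid NaHCO3 takes up HBr so that the electron-rich Z-cinnamyl system should neither ionise nor isomerise.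

Step 5
Reactants: 6 (Z)-3-[4-methoxy-3-(triisopropylsilyloxy)phenyl]prop-2-en-1-yl bromoacetate
Product: 9 (Z)-3-[4-methoxy-3-(triisopropylsilyloxy)phenyl]prop-2-en-1-yl diazoacetate, via N-alkylated ditosylhydrazine 7 (not isolated), via glyoxylate tosylhydrazone 8 (not isolated)
Conditions: TsNHNHTs, DBU, THF, 0 °C
Reagents that add atoms: N,N'-ditosylhydrazine (TsNHNHTs), Cc1ccc(cc1)S(=O)(=O)NNS(=O)(=O)c1ccc(C)cc1
Why: Diazo formation by N-alkylation of the ditosylhydrazine anion with the alpha-bromo ester followed by two base-induced sulfinate eliminations (a Bamford–Stevens-type fragmentation), a mild method that should leave the alkene geometry and the silyl ether untouched.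

Step 6
Reactants: 9 (Z)-3-[4-methoxy-3-(triisopropylsilyloxy)phenyl]prop-2-en-1-yl diazoacetate
Product: 11 (1S,5R,6S)-6-[4-methoxy-3-(triisopropylsilyloxy)phenyl]-3-oxabicyclo[3.1.0]hexan-2-one (all-cis), via rhodium carbene 10 (not isolated)
Conditions: Rh2(5R-MEPY)4 (1 mol%), CH2Cl2, reflux, 9 added by syringe pump over 10 h
Reagents that add atoms: none
Why: Rh2(5R-MEPY)4 takes up the diazo carbon at an axial site and N2 leaves, giving electrophilic carbene 10, which adds to the tethered Z-alkene in one concerted, asynchronous and stereospecific [2+1] event. The closest known reaction type is the enantioselective intramolecular cyclopropanation of Z-substituted allylic diazoacetates by chiral dirhodium carboxamidates. The lactone ring closes in a 5-exo sense through the C1–C5 bond to the proximal alkene carbon, and the cyclopropane closes in the same event through the C1–C6 bond to the distal, benzylic carbon. C1 and C5 are set together by the alkene face that the ester arms of the pyrrolidinone ligands leave open (their cis fusion is forced by the tether), and C6 follows from the Z geometry, which places the aryl group endo and makes the bicycle all-cis. The step needs enantioface selectivity and chemoselectivity for cyclopropanation over carbene dimerisation or attack on the electron-rich arene: the Z substituent, the alkene class best matched to this catalyst, secures the first, and slow addition to the weakly electrophilic carboxamidate carbene secures the second.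

Step 7
Reactants: 11 (1S,5R,6S)-6-[4-methoxy-3-(triisopropylsilyloxy)phenyl]-3-oxabicyclo[3.1.0]hexan-2-one
Product: 12 (4R)-4-{[4-methoxy-3-(triisopropylsilyloxy)phenyl]methyl}oxolan-2-one
Conditions: H2 (3 atm), 10% Pd/C, EtOAc, rt
Reagents that add atoms: none
Why: Catalytic hydrogenolysis of an activated cyclopropane should cleave C1–C6, the only ring bond that is both benzylic and alpha to the carbonyl, which erases C1 and C6 as stereocentres and leaves C5 untouched as the R-configured C4 of the lactone.

Step 8
Reactants: 13 vanillin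
Product: 14 3-methoxy-4-(triisopropylsilyloxy)benzaldehyde
Conditions: TIPSCl, imidazole, DMF, rt
Reagents that add atoms: chlorotriisopropylsilane (TIPSCl), CC(C)[Si](Cl)(C(C)C)C(C)C
Why: Imidazole-promoted O-silylation of the phenol (nucleophilic substitution at silicon) proceeds without touching the aldehyde.

Step 9
Reactants: 14 3-methoxy-4-(triisopropylsilyloxy)benzaldehyde
Product: 15 [3-methoxy-4-(triisopropylsilyloxy)phenyl]methanol
Conditions: NaBH4, MeOH, 0 °C
Reagents that add atoms: none
Why: Hydride reduction of an aryl aldehyde by NaBH4 (nucleophilic addition to the carbonyl group) is chemoselective and should not disturb the aryl silyl ether at 0 °C.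

Step 10
Reactants: 15 [3-methoxy-4-(triisopropylsilyloxy)phenyl]methanol
Product: 16 4-(bromomethyl)-2-methoxy-1-(triisopropylsilyloxy)benzene
Conditions: CBr4, PPh3, CH2Cl2, 0 °C; filtered through a short silica pad and used at once
Reagents that add atoms: tetrabromomethane (CBr4), BrC(Br)(Br)Br
Why: Appel reaction, in which bromide displaces the oxyphosphonium ion of the primary benzylic alcohol under neutral conditions, suiting an electron-rich benzyl bromide that would not survive acid or storage.

Step 11
Reactants: 12 (4R)-4-{[4-methoxy-3-(triisopropylsilyloxy)phenyl]methyl}oxolan-2-one; 16 4-(bromomethyl)-2-methoxy-1-(triisopropylsilyloxy)benzene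
Product: 18 (3R,4R)-3-{[3-methoxy-4-(triisopropylsilyloxy)phenyl]methyl}-4-{[4-methoxy-3-(triisopropylsilyloxy)phenyl]methyl}oxolan-2-one, via lithium enolate 17 (not isolated)
Conditions: LiN(SiMe3)2 (1.05 equiv), THF, −78 °C; then 16, DMPU, −78 to −30 °C
Reagents that add atoms: none
Why: Enolate alkylation (SN2 at the benzylic bromide), in which lithium enolate 17 is attacked on the face opposite the C4 arylmethyl group, sets C3 as R and should give the trans 3,4-disubstituted lactone, the usual outcome for 4-substituted butyrolactone enolates.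

Step 12
Reactants: 18 (3R,4R)-3-{[3-methoxy-4-(triisopropylsilyloxy)phenyl]methyl}-4-{[4-methoxy-3-(triisopropylsilyloxy)phenyl]methyl}oxolan-2-one
Product: 19 (3R,4R)-3-[(4-hydroxy-3-methoxyphenyl)methyl]-4-[(3-hydroxy-4-methoxyphenyl)methyl]oxolan-2-one
Conditions: Bu4NF, AcOH, THF, 0 °C to rt
Reagents that add atoms: none
Why: Fluoride-induced cleavage of both aryl silyl ethers (substitution at silicon driven by the Si–F bond), buffered with AcOH so that the phenoxides are protonated at once and the lactone with its more stable trans C3 centre is not exposed to base.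

Compound list
1 | 5-bromo-2-methoxyphenol | COc1ccc(Br)cc1O | starting material
2 | (5-bromo-2-methoxyphenoxy)triisopropylsilane | COc1ccc(Br)cc1O[Si](C(C)C)(C(C)C)C(C)C | intermediate
3 | propargyl alcohol (prop-2-yn-1-ol) | C#CCO | starting material
4 | 3-[4-methoxy-3-(triisopropylsilyloxy)phenyl]prop-2-yn-1-ol | COc1ccc(C#CCO)cc1O[Si](C(C)C)(C(C)C)C(C)C | intermediate
5 | (Z)-3-[4-methoxy-3-(triisopropylsilyloxy)phenyl]prop-2-en-1-ol | COc1ccc(/C=C\CO)cc1O[Si](C(C)C)(C(C)C)C(C)C | intermediate
6 | (Z)-3-[4-methoxy-3-(triisopropylsilyloxy)phenyl]prop-2-en-1-yl bromoacetate | BrCC(=O)OC/C=C\c1ccc(OC)c(O[Si](C(C)C)(C(C)C)C(C)C)c1 | intermediate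
7 | N-alkylated ditosylhydrazine: (Z)-3-[4-methoxy-3-(triisopropylsilyloxy)phenyl]prop-2-en-1-yl 2-[1,2-bis(4-methylbenzenesulfonyl)hydrazinyl]acetate, formed in the flask | Cc1ccc(cc1)S(=O)(=O)NN(CC(=O)OC/C=C\c1ccc(OC)c(O[Si](C(C)C)(C(C)C)C(C)C)c1)S(=O)(=O)c1ccc(C)cc1 | intermediate
8 | glyoxylate tosylhydrazone: (Z)-3-[4-methoxy-3-(triisopropylsilyloxy)phenyl]prop-2-en-1-yl 2-[2-(4-methylbenzenesulfonyl)hydrazinylidene]acetate, formed in the flask, C=N geometry not defined | Cc1ccc(cc1)S(=O)(=O)NN=CC(=O)OC/C=C\c1ccc(OC)c(O[Si](C(C)C)(C(C)C)C(C)C)c1 | intermediate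
9 | (Z)-3-[4-methoxy-3-(triisopropylsilyloxy)phenyl]prop-2-en-1-yl diazoacetate (precursor of the key step) | [N-]=[N+]=CC(=O)OC/C=C\c1ccc(OC)c(O[Si](C(C)C)(C(C)C)C(C)C)c1 | intermediate
10 | rhodium carbene: the ester carbene of 9 bound to one rhodium of Rh2(5R-MEPY)4, formed in the flask, ligands not drawn | [Rh]=CC(=O)OC/C=C\c1ccc(OC)c(O[Si](C(C)C)(C(C)C)C(C)C)c1 | intermediate
11 | (1S,5R,6S)-6-[4-methoxy-3-(triisopropylsilyloxy)phenyl]-3-oxabicyclo[3.1.0]hexan-2-one (all-cis, aryl endo; product of the key step) | COc1ccc([C@H]2[C@H]3COC(=O)[C@@H]23)cc1O[Si](C(C)C)(C(C)C)C(C)C | intermediate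
12 | (4R)-4-{[4-methoxy-3-(triisopropylsilyloxy)phenyl]methyl}oxolan-2-one | COc1ccc(C[C@H]2COC(=O)C2)cc1O[Si](C(C)C)(C(C)C)C(C)C | intermediate
13 | vanillin (4-hydroxy-3-methoxybenzaldehyde) | COc1cc(C=O)ccc1O | starting material
14 | 3-methoxy-4-(triisopropylsilyloxy)benzaldehyde | COc1cc(C=O)ccc1O[Si](C(C)C)(C(C)C)C(C)C | intermediate
15 | [3-methoxy-4-(triisopropylsilyloxy)phenyl]methanol | COc1cc(CO)ccc1O[Si](C(C)C)(C(C)C)C(C)C | intermediate
16 | 4-(bromomethyl)-2-methoxy-1-(triisopropylsilyloxy)benzene | COc1cc(CBr)ccc1O[Si](C(C)C)(C(C)C)C(C)C | intermediate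
17 | lithium enolate of 12: lithium (4R)-4-{[4-methoxy-3-(triisopropylsilyloxy)phenyl]methyl}-4,5-dihydrofuran-2-olate, formed in the flask | [Li+].[O-]C1=C[C@@H](Cc2ccc(OC)c(O[Si](C(C)C)(C(C)C)C(C)C)c2)CO1 | intermediate
18 | (3R,4R)-3-{[3-methoxy-4-(triisopropylsilyloxy)phenyl]methyl}-4-{[4-methoxy-3-(triisopropylsilyloxy)phenyl]methyl}oxolan-2-one | COc1ccc(C[C@H]2COC(=O)[C@@H]2Cc2ccc(O[Si](C(C)C)(C(C)C)C(C)C)c(OC)c2)cc1O[Si](C(C)C)(C(C)C)C(C)C | intermediate
19 | (3R,4R)-3-[(4-hydroxy-3-methoxyphenyl)methyl]-4-[(3-hydroxy-4-methoxyphenyl)methyl]oxolan-2-one | COc1ccc(C[C@H]2COC(=O)[C@@H]2Cc2ccc(O)c(OC)c2)cc1O | target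

Total step count: 12
Longest linear sequence: 9 steps (steps 1 to 7, then 11 and 12); steps 8 to 10 form the three-step branch to bromide 16.

Steps most likely to fail

Step 6. Enantioface discrimination may prove insufficient with this bulky, electron-rich Z-aryl substituent, or carbene dimerisation may outrun ring closure. The fallback sets out from 4 and comes back at 12, keeping the cyclopropane logic but changing alkene geometry and catalyst class. Trans-selective reduction of the propargylic alcohol with NaAlH2(OCH2CH2OMe)2 in THF at 0 °C should give (E)-3-[4-methoxy-3-(triisopropylsilyloxy)phenyl]prop-2-en-1-ol F1. Acylation and diazo formation as in steps 4 and 5 lead through the (E)-bromoacetate F2 to the (E)-diazoacetate F3. Cyclisation uses Rh2(4R-MPPIM)4, dirhodium tetrakis[methyl (4R)-2-oxo-1-(3-phenylpropanoyl)imidazolidine-4-carboxylate], the carboxamidate matched to E-substituted allylic diazoacetates. By analogy with the 5R series it is expected to select the same alkene face and give the exo-aryl lactone (1S,5R,6R)-6-[4-methoxy-3-(triisopropylsilyloxy)phenyl]-3-oxabicyclo[3.1.0]hexan-2-one F4. Hydrogenolysis as in step 7 removes the benzylic stereocentre and rejoins the route at 12.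

Step 7. Hydrogenolysis may cleave the other benzylic ring bond (C5–C6), leading to the 3-arylmethyl lactone, or may stall because the endo aryl group shields the C1–C6 bond from the catalyst surface. The fallback sets out from 4 and comes back at 12 without any cyclopropane. Exhaustive hydrogenation (H2, 10% Pd/C, EtOAc) should give 3-[4-methoxy-3-(triisopropylsilyloxy)phenyl]propan-1-ol F5. The operations of steps 4 and 5 convert it into its bromoacetate F6 and then its diazoacetate F7. Carbene insertion into the C–H bond beta to the ester oxygen (1,5-insertion), a reaction known for 3-arylpropyl diazoacetates with electron-rich aryl groups under dirhodium carboxamidate catalysis, then closes the lactone directly to 12. Rh2(4R-MPPIM)4 is expected on precedent to give the R lactone; the antipodal catalyst would be used if the configuration proved opposite.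

Step 11. The electron-rich benzylic bromide may ionise and self-condense before C-alkylation, or the product may be alkylated a second time. The fallback sets out from 12 and comes back at 18. Lithium enolate 17 (LiN(SiMe3)2, THF, −78 °C) is added to aldehyde 14 in an aldol reaction that should occur trans to the C4 substituent and give (3S,4R)-3-{hydroxy[3-methoxy-4-(triisopropylsilyloxy)phenyl]methyl}-4-{[4-methoxy-3-(triisopropylsilyloxy)phenyl]methyl}oxolan-2-one F8 as a mixture of carbinol epimers. Hydrogenolysis of the benzylic hydroxyl (H2, Pd(OH)2/C, EtOAc–AcOH) should converge both epimers on 18 and makes steps 9 and 10 unnecessary.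

Further compounds
F1 | step 6 | (E)-3-[4-methoxy-3-(triisopropylsilyloxy)phenyl]prop-2-en-1-ol | COc1ccc(/C=C/CO)cc1O[Si](C(C)C)(C(C)C)C(C)C
F2 | step 6 | (E)-3-[4-methoxy-3-(triisopropylsilyloxy)phenyl]prop-2-en-1-yl bromoacetate | BrCC(=O)OC/C=C/c1ccc(OC)c(O[Si](C(C)C)(C(C)C)C(C)C)c1
F3 | step 6 | (E)-3-[4-methoxy-3-(triisopropylsilyloxy)phenyl]prop-2-en-1-yl diazoacetate | [N-]=[N+]=CC(=O)OC/C=C/c1ccc(OC)c(O[Si](C(C)C)(C(C)C)C(C)C)c1
F4 | step 6 | (1S,5R,6R)-6-[4-methoxy-3-(triisopropylsilyloxy)phenyl]-3-oxabicyclo[3.1.0]hexan-2-one (aryl exo) | COc1ccc([C@@H]2[C@H]3COC(=O)[C@@H]23)cc1O[Si](C(C)C)(C(C)C)C(C)C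
F5 | step 7 | 3-[4-methoxy-3-(triisopropylsilyloxy)phenyl]propan-1-ol | COc1ccc(CCCO)cc1O[Si](C(C)C)(C(C)C)C(C)C
F6 | step 7 | 3-[4-methoxy-3-(triisopropylsilyloxy)phenyl]propyl bromoacetate | BrCC(=O)OCCCc1ccc(OC)c(O[Si](C(C)C)(C(C)C)C(C)C)c1
F7 | step 7 | 3-[4-methoxy-3-(triisopropylsilyloxy)phenyl]propyl diazoacetate | [N-]=[N+]=CC(=O)OCCCc1ccc(OC)c(O[Si](C(C)C)(C(C)C)C(C)C)c1
F8 | step 11 | (3S,4R)-3-{hydroxy[3-methoxy-4-(triisopropylsilyloxy)phenyl]methyl}-4-{[4-methoxy-3-(triisopropylsilyloxy)phenyl]methyl}oxolan-2-one (carbinol epimers) | COc1ccc(C[C@H]2COC(=O)[C@@H]2C(O)c2ccc(O[Si](C(C)C)(C(C)C)C(C)C)c(OC)c2)cc1O[Si](C(C)C)(C(C)C)C(C)C
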